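The ring atoms are labelled C1 (CCl–CH3), C2, C3 (quaternary; CH3 and the C7=C8 bromovinyl group), C4 (CHBr), C5 and C6 (CHCl). The route rests on cutting the ring bond C3–C4: a quaternary carbon carrying an alkenyl group next to heteroatom-bearing C4 is what a γ,γ-disubstituted allylchromium leaves when it adds to an aldehyde. One ligand-controlled intramolecular allylation therefore closes the six-membered ring, makes C3–C4, sets both stereocentres (oxygen trans to vinyl) and releases the C7=C8 vinyl group. Its precursor is an acyclic (3Z,6E)-bromodienal, assembled with both alkene geometries fixed and with the β,γ-unsaturated aldehyde unveiled last; epoxidation, dichlorination, invertive bromination and bromo-olefination then complete the target.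

Key step: step 9

Remark on the chemistry: the sense of induction of the chromium ligand in a ring closure cannot be read off from intermolecular cases, so the (S,S)-ligand is written as the working choice and its mirror image is used if a pilot run shows the opposite sense; compounds 1 and 2 are taken as commercial.

Step 1
Reactants: 1 3-[(tert-butyldimethylsilyl)oxy]propanal; 2 ethyl 2-[bis(2,2,2-trifluoroethoxy)phosphoryl]propanoate
Product: 3 ethyl (2Z)-5-[(tert-butyldimethylsilyl)oxy]-2-methylpent-2-enoate
Conditions: KN(SiMe3)2, 18-crown-6, THF, −78 °C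
Reagents that add atoms: none
Why: Still–Gennari olefination, in which the electron-poor phosphonate eliminates fast from the kinetic adduct, should give the Z trisubstituted enoate (ester carbon cis to the chain), the geometry that later becomes the ring alkene C1=C6.

Step 2
Reactants: 3 ethyl (2Z)-5-[(tert-butyldimethylsilyl)oxy]-2-methylpent-2-enoate
Product: 4 (2Z)-5-[(tert-butyldimethylsilyl)oxy]-2-methylpent-2-en-1-ol
Conditions: i-Bu2AlH, CH2Cl2, −78 → 0 °C
Reagents that add atoms: none
Why: 1,2-Reduction of the enoate with a dialkylaluminium hydride (ester reduction) should give the allylic alcohol and leave the silyl ether and the alkene geometry untouched.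

Step 3
Reactants: 4 (2Z)-5-[(tert-butyldimethylsilyl)oxy]-2-methylpent-2-en-1-ol
Product: 5 {[(3Z)-5-bromo-4-methylpent-3-en-1-yl]oxy}(tert-butyl)dimethylsilane
Conditions: CBr4, PPh3, CH2Cl2, 0 °C
Reagents that add atoms: tetrabromomethane, BrC(Br)(Br)Br
Why: Appel reaction, in which bromide displaces the primary allylic oxyphosphonium by SN2 under neutral conditions, should keep the Z geometry and the silyl ether.

Step 4
Reactants: 5 {[(3Z)-5-bromo-4-methylpent-3-en-1-yl]oxy}(tert-butyl)dimethylsilane
Product: 6 tert-butyldimethyl{[(3Z)-4-methylhept-3-en-6-yn-1-yl]oxy}silane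
Conditions: HC≡CMgBr, CuBr·SMe2 (cat.), THF, 0 °C → rt
Reagents that add atoms: ethynylmagnesium bromide, C#C[Mg]Br
Why: Copper-catalysed coupling of an alkynyl Grignard reagent with a primary allylic bromide should substitute at the CH2 carbon with retention of the Z alkene and give the skipped enyne.

Step 5
Reactants: 6 tert-butyldimethyl{[(3Z)-4-methylhept-3-en-6-yn-1-yl]oxy}silane
Product: 8 (2E,5Z)-8-[(tert-butyldimethylsilyl)oxy]-3,5-dimethylocta-2,5-dien-1-ol, via alkenylalane 7 (not isolated)
Conditions: AlMe3, Cp2ZrCl2 (cat.), CH2Cl2, 0 °C → rt; then (CH2O)n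
Reagents that add atoms: trimethylaluminium, C[Al](C)C; formaldehyde (as paraformaldehyde), C=O
Why: Negishi carboalumination (zirconium-catalysed syn addition of CH3–Al across the terminal alkyne, methyl to the internal carbon) followed by hydroxymethylation of the alkenylalane with retention should give the 2E allylic alcohol, which fixes the allyl geometry on which the key step depends.

Step 6
Reactants: 8 (2E,5Z)-8-[(tert-butyldimethylsilyl)oxy]-3,5-dimethylocta-2,5-dien-1-ol
Product: 9 (2E,5Z)-3,5-dimethylocta-2,5-diene-1,8-diol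
Conditions: Bu4NF, THF, 0 °C → rt
Reagents that add atoms: none
Why: Fluoride-mediated desilylation should free the primary homoallylic alcohol without affecting the skipped diene or the allylic alcohol.

Step 7
Reactants: 9 (2E,5Z)-3,5-dimethylocta-2,5-diene-1,8-diol
Product: 10 (3Z,6E)-8-bromo-4,6-dimethylocta-3,6-dien-1-ol
Conditions: NBS, Me2S, CH2Cl2, −20 → 0 °C
Reagents that add atoms: N-bromosuccinimide, O=C1CCC(=O)N1Br
Why: Corey–Kim halogenation, in which only the allylic alkoxysulfonium salt is displaced by bromide at low temperature while that of the saturated primary alcohol reverts to the alcohol on work-up, should form the allylic bromide chemoselectively.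

Step 8
Reactants: 10 (3Z,6E)-8-bromo-4,6-dimethylocta-3,6-dien-1-ol
Product: 11 (3Z,6E)-8-bromo-4,6-dimethylocta-3,6-dienal
Conditions: Dess–Martin periodinane (DMP), NaHCO3, CH2Cl2, 0 °C; used at once
Reagents that add atoms: none
Why: Dess–Martin oxidation under buffered, non-basic conditions should deliver the β,γ-unsaturated aldehyde at the last moment without conjugation of the 3Z alkene or loss of the allylic bromide.

Step 9
Reactants: 11 (3Z,6E)-8-bromo-4,6-dimethylocta-3,6-dienal
Product: 13 (1R,2S)-2-ethenyl-2,4-dimethylcyclohex-4-en-1-ol, via trimethylsilyl ether 12 (not isolated)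
Conditions: CrCl2 (10 mol%), (S,S)-1,8-bis(4-isopropyl-4,5-dihydro-1,3-oxazol-2-yl)-3,6-diphenyl-9H-carbazole (12 mol%), i-Pr2NEt, Mn, TMSCl, THF, rt, syringe-pump addition of 11 (5 mM); then 1 M HCl
Reagents that add atoms: chlorotrimethylsilane, C[Si](C)(C)Cl (its silyl group stays in intermediate 12 only)
Why: Divalent chromium inserts into the allylic C–Br bond of 11, and the allylchromium (trivalent) binds the aldehyde and hands over its γ-carbon (C3) to the carbonyl carbon (C4) through a closed chair-like six-membered transition state, after which TMSCl frees the metal from the alkoxide and Mn returns it to the divalent state (Nozaki–Hiyama–Kishi allylation). The closest known reactions are the intramolecular chromium allylation of formyl-tethered allylic halides and the catalytic asymmetric intermolecular allylation with chromium–bis(oxazolinyl)carbazole complexes, which are merged here. The one ring is closed in the 6-exo-trig mode onto the carbonyl group, whereas attack through the α-carbon (C8) would require an eight-membered ring. C3 and C4 are set relative to each other by the 6E geometry of the allyl unit, which puts the tether equatorial and the methyl axial on the γ-carbon while the aldehyde chain sits equatorial (chair trans-fused to the nascent cyclohexene), so that oxygen ends trans to vinyl. Their absolute configuration (3S,4R in the ring labels, addition to the Si face of the aldehyde) is set by the chiral ligand on chromium. The step needs γ-regioselectivity, trans-diastereoselectivity and cyclisation in preference to oligomerisation; the six- against eight-membered ring choice, the defined 6E alkene, the 3Z alkene that holds both chain ends on one side, and slow addition at high dilution secure them.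

Step 10
Reactants: 13 (1R,2S)-2-ethenyl-2,4-dimethylcyclohex-4-en-1-ol
Product: 14 (1S,3R,4S,6R)-4-ethenyl-4,6-dimethyl-7-oxabicyclo[4.1.0]heptan-3-ol (epoxide on the ring face of the hydroxyl)
Conditions: VO(acac)2 (cat.), t-BuOOH, CH2Cl2, 0 °C → rt
Reagents that add atoms: tert-butyl hydroperoxide, CC(C)(C)OO
Why: Hydroxyl-directed vanadium-catalysed epoxidation of a cyclic homoallylic alcohol should deliver oxygen from the vanadium alkoxide at C4 to the same face of the electron-rich C1=C6 alkene, which sets C1 and C6 (epoxide cis to OH, anti to vinyl) and spares the vinyl group.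

Step 11
Reactants: 14 (1S,3R,4S,6R)-4-ethenyl-4,6-dimethyl-7-oxabicyclo[4.1.0]heptan-3-ol
Product: 15 (1S,3R,4S,6R)-4-ethenyl-4,6-dimethyl-7-oxabicyclo[4.1.0]heptan-3-yl acetate
Conditions: Ac2O, pyridine, DMAP (cat.), CH2Cl2, rt
Reagents that add atoms: acetic anhydride, CC(=O)OC(C)=O
Why: DMAP-catalysed acylation masks the C4 hydroxyl, which the chlorinating reagent of the next step would otherwise convert into a chloride, and the epoxide is inert to these conditions.

Step 12
Reactants: 15 (1S,3R,4S,6R)-4-ethenyl-4,6-dimethyl-7-oxabicyclo[4.1.0]heptan-3-yl acetate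
Product: 16 (1R,2S,4S,5R)-4,5-dichloro-2-ethenyl-2,4-dimethylcyclohexyl acetate
Conditions: Ph3PCl2, toluene, 0 → 60 °C
Reagents that add atoms: dichlorotriphenylphosphorane, ClP(Cl)(c1ccccc1)(c1ccccc1)c1ccccc1
Why: Deoxydichlorination of an epoxide with Ph3PCl2, in which chloride opens the phosphorus-activated epoxide at the tertiary carbon C1 with inversion and then displaces the C6 oxyphosphonium with a second inversion, should place both chlorines on the face opposite to the epoxide oxygen and so give the cis-dichloride syn to the vinyl group.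

Step 13
Reactants: 16 (1R,2S,4S,5R)-4,5-dichloro-2-ethenyl-2,4-dimethylcyclohexyl acetate
Product: 17 (1R,2S,4S,5R)-4,5-dichloro-2-ethenyl-2,4-dimethylcyclohexan-1-ol
Conditions: K2CO3, MeOH, 0 °C → rt
Reagents that add atoms: none
Why: Base-catalysed transesterification (methanolysis of the acetate) should free the C4 hydroxyl under conditions too mild to eliminate HCl from the tertiary or the secondary chloride.

Step 14
Reactants: 17 (1R,2S,4S,5R)-4,5-dichloro-2-ethenyl-2,4-dimethylcyclohexan-1-ol
Product: 18 (1S,2S,4R,5S)-2-bromo-4,5-dichloro-1-ethenyl-1,5-dimethylcyclohexane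
Conditions: PPh3, CBr4, toluene, rt → 70 °C
Reagents that add atoms: tetrabromomethane, BrC(Br)(Br)Br
Why: Appel reaction, in which bromide attacks the C4 oxyphosphonium from the face opposite to oxygen (SN2), should invert C4 and place bromine cis to the vinyl group, and since the ring alkene is already consumed no homoallylic participation can turn the substitution into retention.

Step 15
Reactants: 18 (1S,2S,4R,5S)-2-bromo-4,5-dichloro-1-ethenyl-1,5-dimethylcyclohexane
Product: 20 (1S,2S,4R,5S)-2-bromo-4,5-dichloro-1,5-dimethylcyclohexane-1-carbaldehyde, via ozonide 19 (not isolated)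
Conditions: O3, CH2Cl2, −78 °C; then PPh3, −78 °C → rt
Reagents that add atoms: ozone, [O-][O+]=O
Why: Ozonolysis with reductive work-up should cleave the vinyl group, now the only alkene, to the aldehyde, which has no α-hydrogen and therefore can neither epimerise nor lose HBr.

Step 16
Reactants: 20 (1S,2S,4R,5S)-2-bromo-4,5-dichloro-1,5-dimethylcyclohexane-1-carbaldehyde
Product: 21 (1S,2S,4R,5S)-2-bromo-1-[(E)-2-bromoethenyl]-4,5-dichloro-1,5-dimethylcyclohexane
Conditions: CrBr2, CHBr3, THF, 0 °C → rt
Reagents that add atoms: bromoform, BrC(Br)Br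
Why: Takai olefination, in which the geminal dichromium species from CHBr3 and divalent chromium adds to the aldehyde and eliminates to the E-bromoalkene, should finish the target; the bromide salt of chromium avoids halogen scrambling and unactivated alkyl chlorides and bromides are inert to the reagent.

Compound list
1 | 3-[(tert-butyldimethylsilyl)oxy]propanal | O=CCCO[Si](C)(C)C(C)(C)C | starting material
2 | ethyl 2-[bis(2,2,2-trifluoroethoxy)phosphoryl]propanoate | CCOC(=O)C(C)P(=O)(OCC(F)(F)F)OCC(F)(F)F | starting material
3 | ethyl (2Z)-5-[(tert-butyldimethylsilyl)oxy]-2-methylpent-2-enoate | CCOC(=O)/C(C)=C\CCO[Si](C)(C)C(C)(C)C | intermediate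
4 | (2Z)-5-[(tert-butyldimethylsilyl)oxy]-2-methylpent-2-en-1-ol | OC/C(C)=C\CCO[Si](C)(C)C(C)(C)C | intermediate
5 | {[(3Z)-5-bromo-4-methylpent-3-en-1-yl]oxy}(tert-butyl)dimethylsilane | BrC/C(C)=C\CCO[Si](C)(C)C(C)(C)C | intermediate
6 | tert-butyldimethyl{[(3Z)-4-methylhept-3-en-6-yn-1-yl]oxy}silane | C#CC/C(C)=C\CCO[Si](C)(C)C(C)(C)C | intermediate
7 | [(1E,4Z)-7-[(tert-butyldimethylsilyl)oxy]-2,4-dimethylhepta-1,4-dien-1-yl]dimethylalane (formed in the flask, not isolated) | C[Al](C)/C=C(\C)C/C(C)=C\CCO[Si](C)(C)C(C)(C)C | intermediate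
8 | (2E,5Z)-8-[(tert-butyldimethylsilyl)oxy]-3,5-dimethylocta-2,5-dien-1-ol | OC/C=C(\C)C/C(C)=C\CCO[Si](C)(C)C(C)(C)C | intermediate
9 | (2E,5Z)-3,5-dimethylocta-2,5-diene-1,8-diol | OC/C=C(\C)C/C(C)=C\CCO | intermediate
10 | (3Z,6E)-8-bromo-4,6-dimethylocta-3,6-dien-1-ol | OCC/C=C(/C)C/C(C)=C/CBr | intermediate
11 | (3Z,6E)-8-bromo-4,6-dimethylocta-3,6-dienal | O=CC/C=C(/C)C/C(C)=C/CBr | intermediate
12 | {[(1R,2S)-2-ethenyl-2,4-dimethylcyclohex-4-en-1-yl]oxy}trimethylsilane (formed in the flask, not isolated) | CC=1C[C@@](C)(C=C)[C@H](O[Si](C)(C)C)CC=1 | intermediate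
13 | (1R,2S)-2-ethenyl-2,4-dimethylcyclohex-4-en-1-ol (hydroxyl trans to vinyl) | CC=1C[C@@](C)(C=C)[C@H](O)CC=1 | intermediate
14 | (1S,3R,4S,6R)-4-ethenyl-4,6-dimethyl-7-oxabicyclo[4.1.0]heptan-3-ol | C[C@@]12C[C@@](C)(C=C)[C@H](O)C[C@@H]1O2 | intermediate
15 | (1S,3R,4S,6R)-4-ethenyl-4,6-dimethyl-7-oxabicyclo[4.1.0]heptan-3-yl acetate | C[C@@]12C[C@@](C)(C=C)[C@H](OC(C)=O)C[C@@H]1O2 | intermediate
16 | (1R,2S,4S,5R)-4,5-dichloro-2-ethenyl-2,4-dimethylcyclohexyl acetate | C[C@]1(Cl)C[C@@](C)(C=C)[C@H](OC(C)=O)C[C@H]1Cl | intermediate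
17 | (1R,2S,4S,5R)-4,5-dichloro-2-ethenyl-2,4-dimethylcyclohexan-1-ol | C[C@]1(Cl)C[C@@](C)(C=C)[C@H](O)C[C@H]1Cl | intermediate
18 | (1S,2S,4R,5S)-2-bromo-4,5-dichloro-1-ethenyl-1,5-dimethylcyclohexane | C[C@]1(Cl)C[C@@](C)(C=C)[C@@H](Br)C[C@H]1Cl | intermediate
19 | 3-[(1S,2S,4R,5S)-2-bromo-4,5-dichloro-1,5-dimethylcyclohexyl]-1,2,4-trioxolane (both epimers at the trioxolane carbon; formed in the flask, not isolated) | C[C@]1(Cl)C[C@@](C)(C2OCOO2)[C@@H](Br)C[C@H]1Cl | intermediate
20 | (1S,2S,4R,5S)-2-bromo-4,5-dichloro-1,5-dimethylcyclohexane-1-carbaldehyde | C[C@]1(Cl)C[C@@](C)(C=O)[C@@H](Br)C[C@H]1Cl | intermediate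
21 | (1S,2S,4R,5S)-2-bromo-1-[(E)-2-bromoethenyl]-4,5-dichloro-1,5-dimethylcyclohexane | C[C@]1(Cl)C[C@@](C)(/C=C/Br)[C@@H](Br)C[C@H]1Cl | target

Total step count: 16. Longest linear sequence: 16 steps (from 1 to 21).

Steps most likely to fail

First, step 9. What may go wrong is weak facial control by the chiral chromium complex in a ring closure for which it has not been tuned, and erosion of the trans relationship through the cis-fused transition state or through E/Z equilibration of the allylchromium. A ligand-free background reaction on activated manganese and oligomerisation of the sensitive aldehyde are further risks. The fallback sets out from 11 and comes back at 13. Cyclisation of 11 with stoichiometric CrCl2 in THF without ligand would give 13 together with its mirror image (1S,2R)-2-ethenyl-2,4-dimethylcyclohex-4-en-1-ol F1. Esterification of the mixture with (2R)-methoxy(phenyl)acetic acid (DCC, DMAP, CH2Cl2) would give the diastereomers (1R,2S)-2-ethenyl-2,4-dimethylcyclohex-4-en-1-yl (2R)-methoxy(phenyl)acetate F2 and (1S,2R)-2-ethenyl-2,4-dimethylcyclohex-4-en-1-yl (2R)-methoxy(phenyl)acetate F3, which are separated by chromatography. Methanolysis of F2 (K2CO3, MeOH) returns 13.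

Second, step 14. What may go wrong is slow substitution at a carbon flanked by the quaternary C3 and shielded on its upper face by the syn C6 chlorine, so that E2 elimination towards C5 or ionisation with a 1,2-shift of the vinyl group overtakes the SN2 path. The fallback moves the substitution to the epoxide stage and uses a sulfonate instead of a phosphonium leaving group; it sets out from 14 and comes back at 18. Treatment of 14 with Tf2O and pyridine (CH2Cl2, −40 °C) would give (1S,3R,4S,6R)-4-ethenyl-4,6-dimethyl-7-oxabicyclo[4.1.0]heptan-3-yl trifluoromethanesulfonate F4. Displacement with Bu4NBr in toluene at low temperature would give, with inversion, (1S,3S,4S,6R)-3-bromo-4-ethenyl-4,6-dimethyl-7-oxabicyclo[4.1.0]heptane F5, whose upper face at C4 is not yet hindered by a chlorine. Deoxydichlorination of F5 with Ph3PCl2 as in step 12 then gives 18 directly, which also removes the acetate steps.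

Third, step 12. What may go wrong is opening of the activated epoxide with carbocation character at C1 or at the wrong carbon, and chloronium participation in the second substitution; each would lead to the trans-dichloride, to allylic chlorides by elimination, or to rearranged ketones. The fallback separates the two inversions; it sets out from 15 and comes back at 16. Ring opening with HCl (dioxane, CH2Cl2, −20 °C) at the tertiary carbon would give (1R,2S,4S,5S)-4-chloro-2-ethenyl-5-hydroxy-2,4-dimethylcyclohexyl acetate F6. Triflation (Tf2O, pyridine, −40 °C) would give (1R,2S,4S,5S)-4-chloro-2-ethenyl-2,4-dimethyl-5-{[(trifluoromethyl)sulfonyl]oxy}cyclohexyl acetate F7, and SN2 displacement with Bu4NCl in toluene inverts C6 to give 16.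

Further compounds
F1 | step 9 | (1S,2R)-2-ethenyl-2,4-dimethylcyclohex-4-en-1-ol | CC=1C[C@](C)(C=C)[C@@H](O)CC=1
F2 | step 9 | (1R,2S)-2-ethenyl-2,4-dimethylcyclohex-4-en-1-yl (2R)-methoxy(phenyl)acetate | CC=1C[C@@](C)(C=C)[C@H](OC(=O)[C@H](OC)c2ccccc2)CC=1
F3 | step 9 | (1S,2R)-2-ethenyl-2,4-dimethylcyclohex-4-en-1-yl (2R)-methoxy(phenyl)acetate | CC=1C[C@](C)(C=C)[C@@H](OC(=O)[C@H](OC)c2ccccc2)CC=1
F4 | step 14 | (1S,3R,4S,6R)-4-ethenyl-4,6-dimethyl-7-oxabicyclo[4.1.0]heptan-3-yl trifluoromethanesulfonate | C[C@@]12C[C@@](C)(C=C)[C@H](OS(=O)(=O)C(F)(F)F)C[C@@H]1O2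
F5 | step 14 | (1S,3S,4S,6R)-3-bromo-4-ethenyl-4,6-dimethyl-7-oxabicyclo[4.1.0]heptane | C[C@@]12C[C@@](C)(C=C)[C@@H](Br)C[C@@H]1O2
F6 | step 12 | (1R,2S,4S,5S)-4-chloro-2-ethenyl-5-hydroxy-2,4-dimethylcyclohexyl acetate | C[C@]1(Cl)C[C@@](C)(C=C)[C@H](OC(C)=O)C[C@@H]1O
F7 | step 12 | (1R,2S,4S,5S)-4-chloro-2-ethenyl-2,4-dimethyl-5-{[(trifluoromethyl)sulfonyl]oxy}cyclohexyl acetate | C[C@]1(Cl)C[C@@](C)(C=C)[C@H](OC(C)=O)C[C@@H]1OS(=O)(=O)C(F)(F)F
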